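In decalin numbering (ring A: C1–C4, C4a, C8a, acid chain at C1, isopropylidene at C2; ring B: C4a, C5–C8, C8a, CH2Ar and CH3 at C5, CH3 at C6 and C8a) everything rests on opening ring B at C5–C6 and C8–C8a. Because the quaternary carbons C5 and C8a flank C4a, C5–C4a–C8a can be the activated CH2, ketone carbon and ethyl CH2 of a 3-oxopentanoate, and C6–C7–C8 with its methyl is crotonaldehyde. One organocatalytic Michael/aldol-condensation domino joins them to (R)-2,5-dimethylcyclohex-2-enone and sets C6; C5 and C8a are then quaternised by enolate alkylations and ring A is closed by Dieckmann condensation.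

Key step: step 1

Remark: 1, 2 and 8 are taken as catalogue compounds; core carbons are referred to by the decalin numbering above.

Step 1
Reactants: 1 tert-butyl 3-oxopentanoate; 2 (E)-but-2-enal
Product: 5 (5R)-2,5-dimethylcyclohex-2-en-1-one, via Michael adduct 3 (not isolated), via keto aldehyde 4 (not isolated)
Conditions: (S)-2-{bis[3,5-bis(trifluoromethyl)phenyl](trimethylsilyloxy)methyl}pyrrolidine (10 mol %), PhCO2H (10 mol %), toluene, 0 °C to rt; then TsOH·H2O, toluene, 80 °C, same flask
Reagents that add atoms: none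
Why: The secondary amine condenses with 2 to an E-configured s-trans iminium ion, and the enol of 1 adds through its C2 to the β-carbon on the face away from the bis(aryl)(silyloxy)methyl group (iminium-catalysed Michael addition), which forms the C5–C6 bond and should set C6 as R. Hydrolysis releases the catalyst and 3; TsOH then cleaves the tert-butyl ester, the β-keto acid loses CO2 to give 4, and the enol of the ethyl ketone attacks the aldehyde and dehydrates (intramolecular aldol condensation), which forms C8=C8a. The closest known reaction type is the organocatalytic domino Michael/aldol condensation of β-keto esters with enals to 5-substituted cyclohex-2-enones, a Robinson-type [3+3] annulation. The one ring that closes does so in a 6-(enolendo)-exo-trig aldol mode. The single stereocentre, C6, is controlled by the catalyst alone, and the C5 centre of 3 is lost on decarboxylation. The step needs face selectivity at the iminium ion, secured by the bulky catalyst, and one sense of aldol closure, secured because only the ethyl CH2 can reach the aldehyde through a six-membered ring (the other α-carbon would close a four-membered ring).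

Step 2
Reactants: 5 (5R)-2,5-dimethylcyclohex-2-en-1-one
Product: 7 (5R,6S)-2,5,6-trimethylcyclohex-2-en-1-one, via lithium dienolate 6 (not isolated)
Conditions: LiN(i-Pr)2, THF, −78 °C; MeI, −78 to 0 °C
Reagents that add atoms: iodomethane, CI
Why: Kinetic deprotonation gives the cross-conjugated α′-enolate 6, and enolate alkylation places the methyl at decalin C5 anti to the neighbouring C6 methyl; this centre is made planar again in step 5, so its configuration is of no consequence.

Step 3
Reactants: 8 2,6-dimethylbenzene-1,4-diol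
Product: 9 2,5-dimethoxy-1,3-dimethylbenzene
Conditions: MeI, K2CO3, acetone, reflux
Reagents that add atoms: iodomethane, CI
Why: Williamson ether synthesis caps both phenols so that the arene survives the strong bases and reductants used later.

Step 4
Reactants: 9 2,5-dimethoxy-1,3-dimethylbenzene
Product: 10 1-(bromomethyl)-2,5-dimethoxy-3-methylbenzene
Conditions: NBS (1.0 equiv), AIBN (cat.), PhCF3, 80 °C
Reagents that add atoms: N-bromosuccinimide, O=C1CCC(=O)N1Br
Why: Wohl–Ziegler radical bromination; the two benzylic methyl groups are equivalent by symmetry, so only one monobromide can form, and radical conditions in a non-polar solvent favour the side chain over the ring.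

Step 5
Reactants: 7 (5R,6S)-2,5,6-trimethylcyclohex-2-en-1-one; 10 1-(bromomethyl)-2,5-dimethoxy-3-methylbenzene
Product: 12 (5R,6S)-6-[(2,5-dimethoxy-3-methylphenyl)methyl]-2,5,6-trimethylcyclohex-2-en-1-one, via lithium dienolate 11 (not isolated)
Conditions: LiN(i-Pr)2, THF, −78 °C; 10, DMPU, −78 to 0 °C
Reagents that add atoms: none
Why: Enolate alkylation: the tetrasubstituted α′-enolate 11 should be attacked by the benzylic bromide on the face opposite the adjacent C6 methyl, which sets the quaternary decalin C5 with CH2Ar trans and CH3 cis to that methyl.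

Step 6
Reactants: 12 (5R,6S)-6-[(2,5-dimethoxy-3-methylphenyl)methyl]-2,5,6-trimethylcyclohex-2-en-1-one
Product: 14 methyl 2-[(1S,3S,4R)-3-[(2,5-dimethoxy-3-methylphenyl)methyl]-1,3,4-trimethyl-2-oxocyclohexyl]acetate, via lithium enolate 13 (not isolated)
Conditions: LiBH(s-Bu)3, THF, −78 °C; BrCH2CO2Me, DMPU, −78 to 0 °C
Reagents that add atoms: methyl bromoacetate, COC(=O)CBr
Why: Reductive alkylation (Ganem): 1,4-hydride delivery gives the tetrasubstituted enolate 13 regiospecifically, and alkylation should occur on the face away from the pseudoaxial C5 methyl, as in the reductive alkylation of clerodane-type enones, so that the new quaternary C8a carries its methyl cis to the C5 and C6 methyls.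

Step 7
Reactants: 14 methyl 2-[(1S,3S,4R)-3-[(2,5-dimethoxy-3-methylphenyl)methyl]-1,3,4-trimethyl-2-oxocyclohexyl]acetate
Product: 15 methyl 2-[(1S,3S,4R)-3-[(2,5-dimethoxy-3-methylphenyl)methyl]-1,3,4-trimethyl-2-methylidenecyclohexyl]acetate
Conditions: Zn, CH2Br2, TiCl4, THF/CH2Cl2, 0 °C to rt
Reagents that add atoms: dibromomethane, BrCBr
Why: Takai–Lombardo methylenation: the small, non-basic zinc–titanium methylene reagent adds to the non-enolisable ketone and leaves the ester alone, which turns the carbonyl carbon (decalin C4a) into an exocyclic alkene whose CH2 is the future C4.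

Step 8
Reactants: 15 methyl 2-[(1S,3S,4R)-3-[(2,5-dimethoxy-3-methylphenyl)methyl]-1,3,4-trimethyl-2-methylidenecyclohexyl]acetate
Product: 17 dimethyl 2-[(1S,3S,4R)-3-[(2,5-dimethoxy-3-methylphenyl)methyl]-1,3,4-trimethyl-2-methylidenecyclohexyl]pentanedioate (both epimers at C2 of the diester), via lithium ester enolate 16 (not isolated)
Conditions: LiN(i-Pr)2, THF, −78 °C; methyl acrylate, −78 °C; aq. NH4Cl
Reagents that add atoms: methyl acrylate, C=CC(=O)OC
Why: With the ketone gone the ester α-CH2 (decalin C1) is the only acidic C–H, so one ester enolate forms and undergoes Michael addition to methyl acrylate to install the propanoate side chain; the new stereocentre is left uncontrolled because it is equilibrated in step 11.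

Step 9
Reactants: 17 dimethyl 2-[(1S,3S,4R)-3-[(2,5-dimethoxy-3-methylphenyl)methyl]-1,3,4-trimethyl-2-methylidenecyclohexyl]pentanedioate
Product: 18 dimethyl 2-[3-[(2,5-dimethoxy-3-methylphenyl)methyl]-2-(3-methoxy-3-oxopropyl)-1,3,4-trimethylcyclohexyl]pentanedioate (ring methyls at C1, C3 and C4 mutually cis, H-2 trans to them)
Conditions: BrCH2CO2Me (excess), (Me3Si)3SiH (slow addition), AIBN (cat.), benzene, 80 °C
Reagents that add atoms: methyl bromoacetate, COC(=O)CBr
Why: Reductive radical (Giese/Kharasch-type) hydroalkylation: the electrophilic methoxycarbonylmethyl radical adds to the CH2 terminus of the electron-rich 1,1-disubstituted alkene, and the tertiary C4a radical should take hydrogen from the silane on its axial face, opposite the two axial methyls at C5 and C8a, which sets H-4a trans to the C8a methyl.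

Step 10
Reactants: 18 dimethyl 2-[3-[(2,5-dimethoxy-3-methylphenyl)methyl]-2-(3-methoxy-3-oxopropyl)-1,3,4-trimethylcyclohexyl]pentanedioate
Product: 19 methyl (4aR,5S,6R,8aR)-5-[(2,5-dimethoxy-3-methylphenyl)methyl]-1-(3-methoxy-3-oxopropyl)-5,6,8a-trimethyl-2-oxodecahydronaphthalene-3-carboxylate (mixture at C1 and C3)
Conditions: KOt-Bu, THF, 0 °C to rt; aq. HCl
Reagents that add atoms: none
Why: Dieckmann condensation closes ring A as a six-membered β-keto ester (6-exo-trig acyl substitution), the enolisable product 19 being the thermodynamic sink; closure in the opposite sense would give an isomer that converges on the same ketone in step 11.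

Step 11
Reactants: 19 methyl (4aR,5S,6R,8aR)-5-[(2,5-dimethoxy-3-methylphenyl)methyl]-1-(3-methoxy-3-oxopropyl)-5,6,8a-trimethyl-2-oxodecahydronaphthalene-3-carboxylate
Product: 20 methyl 3-[(1S,4aR,5S,6R,8aR)-5-[(2,5-dimethoxy-3-methylphenyl)methyl]-5,6,8a-trimethyl-2-oxodecahydronaphthalen-1-yl]propanoate
Conditions: LiCl, H2O, DMSO, 150 °C
Reagents that add atoms: none
Why: Krapcho dealkoxycarbonylation removes the activated ester only, and C1, now α to the ketone, should equilibrate through the enol to the epimer with the side chain equatorial, cis to the C8a methyl, as required.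

Step 12
Reactants: 20 methyl 3-[(1S,4aR,5S,6R,8aR)-5-[(2,5-dimethoxy-3-methylphenyl)methyl]-5,6,8a-trimethyl-2-oxodecahydronaphthalen-1-yl]propanoate
Product: 21 methyl 3-[(1S,4aR,5S,6R,8aR)-5-[(2,5-dimethoxy-3-methylphenyl)methyl]-5,6,8a-trimethyl-2-(propan-2-ylidene)decahydronaphthalen-1-yl]propanoate
Conditions: TiCl4, Zn, pyridine, THF, reflux; acetone (excess)
Reagents that add atoms: acetone, CC(C)=O
Why: McMurry cross-coupling with excess acetone on low-valent titanium deoxygenates both carbonyl partners to the tetrasubstituted isopropylidene alkene, which fixes the double bond exocyclic at C2 and removes the acidity of H-1.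

Step 13
Reactants: 21 methyl 3-[(1S,4aR,5S,6R,8aR)-5-[(2,5-dimethoxy-3-methylphenyl)methyl]-5,6,8a-trimethyl-2-(propan-2-ylidene)decahydronaphthalen-1-yl]propanoate
Product: 22 3-[(1S,4aR,5S,6R,8aR)-5-[(2,5-dihydroxy-3-methylphenyl)methyl]-5,6,8a-trimethyl-2-(propan-2-ylidene)decahydronaphthalen-1-yl]propanoic acid
Conditions: NaSEt, DMF, 130 °C, argon; aq. HCl
Reagents that add atoms: none
Why: Nucleophilic (SN2) demethylation by ethanethiolate cleaves both aryl methyl ethers and the methyl ester in one operation and does not touch the alkene.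

Step 14
Reactants: 22 3-[(1S,4aR,5S,6R,8aR)-5-[(2,5-dihydroxy-3-methylphenyl)methyl]-5,6,8a-trimethyl-2-(propan-2-ylidene)decahydronaphthalen-1-yl]propanoic acid
Product: 23 3-[(1S,4aR,5S,6R,8aR)-5-[(5-acetoxy-2-hydroxy-3-methylphenyl)methyl]-5,6,8a-trimethyl-2-(propan-2-ylidene)decahydronaphthalen-1-yl]propanoic acid
Conditions: Ac2O (1.1 equiv), NaHCO3, Na2S2O4 (cat.), THF/H2O, 0 °C
Reagents that add atoms: acetic anhydride, CC(=O)OC(C)=O
Why: Schotten–Baumann acetylation: the phenoxide flanked by two ring hydrogens should be acylated, the one between the methyl and the neopentyl-type CH2 group is shielded, and any mixed anhydride of the acid hydrolyses in the aqueous medium.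

Compound list
1 | tert-butyl 3-oxopentanoate | CCC(=O)CC(=O)OC(C)(C)C | starting material
2 | (E)-but-2-enal | C/C=C/C=O | starting material
3 | tert-butyl (3R)-3-methyl-5-oxo-2-propanoylpentanoate (both epimers at C2) | CCC(=O)C(C(=O)OC(C)(C)C)[C@H](C)CC=O | intermediate
4 | (3R)-3-methyl-5-oxoheptanal | CCC(=O)C[C@H](C)CC=O | intermediate
5 | (5R)-2,5-dimethylcyclohex-2-en-1-one | CC1=CC[C@@H](C)CC1=O | intermediate
6 | lithium (3R)-3,6-dimethylcyclohexa-1,5-dien-1-olate | [Li+].CC1=CC[C@@H](C)C=C1[O-] | intermediate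
7 | (5R,6S)-2,5,6-trimethylcyclohex-2-en-1-one (5,6-trans) | C[C@@H]1C(=O)C(C)=CC[C@H]1C | intermediate
8 | 2,6-dimethylbenzene-1,4-diol | Cc1cc(O)cc(C)c1O | starting material
9 | 2,5-dimethoxy-1,3-dimethylbenzene | COc1cc(C)c(OC)c(C)c1 | intermediate
10 | 1-(bromomethyl)-2,5-dimethoxy-3-methylbenzene | COc1cc(C)c(OC)c(CBr)c1 | intermediate
11 | lithium (3R)-2,3,6-trimethylcyclohexa-1,5-dien-1-olate | [Li+].CC1=C([O-])C(C)=CC[C@H]1C | intermediate
12 | (5R,6S)-6-[(2,5-dimethoxy-3-methylphenyl)methyl]-2,5,6-trimethylcyclohex-2-en-1-one | COc1cc(C)c(OC)c(C[C@]2(C)C(=O)C(C)=CC[C@H]2C)c1 | intermediate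
13 | lithium (5R,6S)-6-[(2,5-dimethoxy-3-methylphenyl)methyl]-2,5,6-trimethylcyclohex-1-en-1-olate | [Li+].COc1cc(C)c(OC)c(C[C@]2(C)C([O-])=C(C)CC[C@H]2C)c1 | intermediate
14 | methyl 2-[(1S,3S,4R)-3-[(2,5-dimethoxy-3-methylphenyl)methyl]-1,3,4-trimethyl-2-oxocyclohexyl]acetate (three ring methyls cis) | COc1cc(C)c(OC)c(C[C@]2(C)C(=O)[C@](C)(CC(=O)OC)CC[C@H]2C)c1 | intermediate
15 | methyl 2-[(1S,3S,4R)-3-[(2,5-dimethoxy-3-methylphenyl)methyl]-1,3,4-trimethyl-2-methylidenecyclohexyl]acetate | COc1cc(C)c(OC)c(C[C@]2(C)C(=C)[C@](C)(CC(=O)OC)CC[C@H]2C)c1 | intermediate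
16 | lithium enolate of ester 15 (1-methoxyethen-1-olate on the ring C1 substituent) | [Li+].COc1cc(C)c(OC)c(C[C@]2(C)C(=C)[C@](C)(C=C([O-])OC)CC[C@H]2C)c1 | intermediate
17 | dimethyl 2-[(1S,3S,4R)-3-[(2,5-dimethoxy-3-methylphenyl)methyl]-1,3,4-trimethyl-2-methylidenecyclohexyl]pentanedioate (both epimers at C2 of the diester) | COc1cc(C)c(OC)c(C[C@]2(C)C(=C)[C@](C)(C(CCC(=O)OC)C(=O)OC)CC[C@H]2C)c1 | intermediate
18 | dimethyl 2-[3-[(2,5-dimethoxy-3-methylphenyl)methyl]-2-(3-methoxy-3-oxopropyl)-1,3,4-trimethylcyclohexyl]pentanedioate (ring methyls cis, H-2 trans to them; both epimers at C2 of the diester) | COc1cc(C)c(OC)c(C[C@]2(C)[C@@H](CCC(=O)OC)[C@](C)(C(CCC(=O)OC)C(=O)OC)CC[C@H]2C)c1 | intermediate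
19 | methyl (4aR,5S,6R,8aR)-5-[(2,5-dimethoxy-3-methylphenyl)methyl]-1-(3-methoxy-3-oxopropyl)-5,6,8a-trimethyl-2-oxodecahydronaphthalene-3-carboxylate (mixture at C1 and C3) | COc1cc(C)c(OC)c(C[C@]2(C)[C@H]3CC(C(=O)OC)C(=O)C(CCC(=O)OC)[C@]3(C)CC[C@H]2C)c1 | intermediate
20 | methyl 3-[(1S,4aR,5S,6R,8aR)-5-[(2,5-dimethoxy-3-methylphenyl)methyl]-5,6,8a-trimethyl-2-oxodecahydronaphthalen-1-yl]propanoate | COc1cc(C)c(OC)c(C[C@]2(C)[C@H]3CCC(=O)[C@@H](CCC(=O)OC)[C@]3(C)CC[C@H]2C)c1 | intermediate
21 | methyl 3-[(1S,4aR,5S,6R,8aR)-5-[(2,5-dimethoxy-3-methylphenyl)methyl]-5,6,8a-trimethyl-2-(propan-2-ylidene)decahydronaphthalen-1-yl]propanoate | COc1cc(C)c(OC)c(C[C@]2(C)[C@H]3CCC(=C(C)C)[C@@H](CCC(=O)OC)[C@]3(C)CC[C@H]2C)c1 | intermediate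
22 | 3-[(1S,4aR,5S,6R,8aR)-5-[(2,5-dihydroxy-3-methylphenyl)methyl]-5,6,8a-trimethyl-2-(propan-2-ylidene)decahydronaphthalen-1-yl]propanoic acid | Cc1cc(O)cc(C[C@]2(C)[C@H]3CCC(=C(C)C)[C@@H](CCC(=O)O)[C@]3(C)CC[C@H]2C)c1O | intermediate
23 | 3-[(1S,4aR,5S,6R,8aR)-5-[(5-acetoxy-2-hydroxy-3-methylphenyl)methyl]-5,6,8a-trimethyl-2-(propan-2-ylidene)decahydronaphthalen-1-yl]propanoic acid (CNP0144688.2) | CC(=O)Oc1cc(C)c(O)c(C[C@]2(C)[C@H]3CCC(=C(C)C)[C@@H](CCC(=O)O)[C@]3(C)CC[C@H]2C)c1 | target

Total steps: 14. Longest linear sequence: 12 steps (steps 1, 2, 5–14; the arene branch 3, 4, 5–14 is equally long).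

Steps most likely to fail

Step 7. Addition of the methylene reagent may stall at a carbonyl flanked by two quaternary carbons, so that no reaction or attack at the ester takes over. The fallback sets out from 14 and replaces direct methylenation by epoxidation and deoxygenation. Dimethylsulfonium methylide (Me3S+ I−, n-BuLi, THF, 0 °C) should add to the ketone and close to the spiro-epoxide F1 (Corey–Chaykovsky). Cp2TiCl (trivalent titanium, made from Cp2TiCl2 and Zn) in THF should then open F1 to the tertiary radical and eliminate the titanium-bound oxygen (Nugent–RajanBabu deoxygenation). The route is rejoined at 15.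

Step 12. The reductive coupling may stop at the pinacol stage or be outrun by self-coupling of acetone and slow attack on the ester, because the ketone is α-branched and shielded by the axial C8a methyl. The fallback sets out from 20 and builds the alkene by addition and reductive transposition. CeCl3-promoted 1,2-addition of isopropenylmagnesium bromide (THF, −78 °C) should give the tertiary allylic alcohol F2. Et3SiH/CF3CO2H (CH2Cl2, −40 °C) should ionise it and deliver hydride to the CH2 terminus of the allyl cation (ionic hydrogenation with allylic transposition). The route is rejoined at 21.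

Step 6. Facial selectivity in the alkylation of the tetrasubstituted enolate may be poor, or O-alkylation may compete, which would give the C8a epimer. The fallback sets out from 12 and puts the new C–C bond under ligand control. The same conjugate reduction, with allyl chloroformate as the trap, should give the allyl enol carbonate F3. Pd2(dba)3 (zerovalent palladium) with the matching enantiomer of the t-BuPHOX ligand should move the allyl group to carbon with loss of CO2 (Tsuji–Stoltz decarboxylative allylic alkylation) to give the α-allyl ketone F4. OsO4 (cat.)/NaIO4 should cleave the alkene to the aldehyde F5, and I2, KOH, MeOH should oxidise F5 to the methyl ester. The route is rejoined at 14.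

Further compounds
F1 | step 7 | methyl 2-[spiro-epoxide of 14: 3-[(2,5-dimethoxy-3-methylphenyl)methyl]-1,3,4-trimethyl-2-spiro-oxiranylcyclohexyl]acetate | COc1cc(C)c(OC)c(C[C@]2(C)C3(CO3)[C@](C)(CC(=O)OC)CC[C@H]2C)c1
F2 | step 12 | methyl 3-[(1S,4aR,5S,6R,8aR)-5-[(2,5-dimethoxy-3-methylphenyl)methyl]-2-hydroxy-5,6,8a-trimethyl-2-(prop-1-en-2-yl)decahydronaphthalen-1-yl]propanoate | COc1cc(C)c(OC)c(C[C@]2(C)[C@H]3CCC(O)(C(C)=C)[C@@H](CCC(=O)OC)[C@]3(C)CC[C@H]2C)c1
F3 | step 6 | (5R,6S)-6-[(2,5-dimethoxy-3-methylphenyl)methyl]-2,5,6-trimethylcyclohex-1-en-1-yl prop-2-en-1-yl carbonate | COc1cc(C)c(OC)c(C[C@]2(C)C(OC(=O)OCC=C)=C(C)CC[C@H]2C)c1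
F4 | step 6 | (2S,5R,6S)-6-[(2,5-dimethoxy-3-methylphenyl)methyl]-2,5,6-trimethyl-2-(prop-2-en-1-yl)cyclohexan-1-one (three ring methyls cis) | COc1cc(C)c(OC)c(C[C@]2(C)C(=O)[C@](C)(CC=C)CC[C@H]2C)c1
F5 | step 6 | 2-[(1S,3S,4R)-3-[(2,5-dimethoxy-3-methylphenyl)methyl]-1,3,4-trimethyl-2-oxocyclohexyl]acetaldehyde | COc1cc(C)c(OC)c(C[C@]2(C)C(=O)[C@](C)(CC=O)CC[C@H]2C)c1
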